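# Target: synthesis design around a Claisen–Dieckmann construction of ring A

## The problem

The target is an achiral flavonol. Its 3-hydroxy-4H-chromen-4-one (rings A and C) is bonded through C2 to ring B, which is the benzo ring of a 2,2-dimethyl-2H-chromene attached at chromene C7, so the pyran oxygen sits on C3' and the pyran carbon on C4'. Ring A is hexasubstituted: oxygen on C5, C7 and C8a alternates with carbon on C6 (prenyl), C8 (prenyl) and C4a (the C4 carbonyl). The difficulty on ring A is therefore purely positional: two identical C5 units must sit on two defined carbons of a phloroglucinol, and the third carbon must stay free for acylation. There is no stereocentre, so nothing has to be set or relayed. The open questions are position (C6/C8 against C4a on ring A, C4' against C2' on ring B) and C- against O-bond formation. The fragile groups are the two prenyl alkenes, each ortho to a phenol, which close to chromans under protic or Lewis acids and are attacked by halogens and epoxidising oxidants. The chromene alkene behaves similarly, and the free diprenylphloroglucinol is electron-rich and air-sensitive. Friedel–Crafts and Houben–Hoesch acylation, hydrogenolysis and boron trihalide ether cleavage are thus excluded once the prenyl groups are present. The enabling feature is that the three ring A oxygens are 1,3,5-related and the C7 oxygen is flanked by both prenylated carbons. Ring A is therefore a cyclised 3,5-dioxo ester: C8a–C4a–C5–C6 maps onto a β-keto ester with prenyl on its γ-carbon, and C7–C8 onto a prenylated acetate.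

## Retrosynthesis

**Ring C (O1–C2).** Target 22 is opened at O1–C2 to the 2-alkoxy-1,3-diketone 20, which carries the C3 oxygen at the final oxidation level. The neighbouring cut, an Algar–Flynn–Oyamada oxidation of a chalcone, would need alkaline peroxide and a selectively mono-deprotected 2'-hydroxy-6'-alkoxychalcone, a substitution pattern known to divert such oxidations towards aurones. Diketone 20 contains every carbon and oxygen of 22. The forward step must remove four methoxymethyl (MOM) acetals and cyclodehydrate without touching the prenyl groups.

**C2–C3.** Diketone 20 is cut between the central carbon and the ring B carbonyl into ketone 14 and chromene acid 18, used as its chloride 19. A Baker–Venkataraman acyl transfer forms the same bond but needs one free ortho phenol, hence a partial deprotection and an esterification. Direct enolate aroylation needs neither. The forward reaction must acylate on carbon, not oxygen.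

**C4–C4a.** Ketone 14 is cut at the aryl–carbonyl bond into the tris-MOM ether 10 and the glycolic Weinreb amide 13, made in two steps from methyl glycolate 11 through ester 12. Electrophilic acylation of triol 9 would need acids that cyclise o-prenylphenols. Arene 10 has one ring hydrogen, flanked by two MOM ethers, which is the ideal site for directed lithiation. MOM is chosen because it directs metalation, survives organolithiums and amide bases, and leaves under the acid that closes ring C. Benzyl, methyl and silyl ethers fail on removal or on direction. Ether 10 comes from triol 9 by O-alkylation.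

**Ring A (C6–C7 and C8–C8a).** Triol 9 is cut into the γ-prenylated β-keto ester 3 and the prenylacetate 7, with the 3,5-dioxo ester 8 as the link. Direct prenylation of phloroglucinol would give mono-, di-, tri- and geminally alkylated products. Here each prenyl group is already bonded to the carbon that becomes C6 or C8. A hexasubstituted benzene becomes two acyclic esters of ten and eight carbons. The forward step must acylate at the γ-carbon and then close through carbon.

**The two esters.** Keto ester 3 is cut at its γ-carbon into methyl acetoacetate 1 and prenyl bromide 2 (dianion alkylation). Ester 7 is cut at C3–C4 into 2-methylbut-3-en-2-ol 4 and trimethyl orthoacetate 5 (Johnson–Claisen rearrangement through ketene acetal 6). This takes one step, where malonate alkylation followed by dealkoxycarbonylation takes two.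

**Ring B.** Acid 18 is cut at the carboxyl carbon to bromochromene 17. Its pyran ring is cut at O–CMe2 and C4–C3' back to 4-bromo-2-hydroxybenzaldehyde 15 and an isobutenyl Grignard reagent, through allylic alcohol 16. The usual aryl propargyl ether rearrangement of a meta-substituted phenol can close onto either ortho carbon and would give 5- and 7-substituted chromenes. In 15 the aldehyde carbon becomes chromene C4, so the bromine arrives at C7 without ambiguity.

## Roads not taken

**Alternative 1:** All three C5 units are cut from a plain flavonol core. The precursor is 5,7-bis(2-methylbut-3-en-2-yloxy)-2-[3-(2-methylbut-3-yn-2-yloxy)phenyl]-4-oxo-4H-chromen-3-yl benzoate A2. Heating it with Eu(fod)3 should move both tertiary allyl groups to C6 and C8 by [3,3] shifts. The propargyl ether should rearrange, shift hydrogen and close by oxa-6π electrocyclisation, giving the target's 3-benzoate A1.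
- Merits: four bonds and one ring form in one flask, and the core needs only routine flavonol chemistry without prenyl groups. On step count and convergence this road is clearly better than the chosen one.
- Weak points: three independent regiochemical choices must all fall correctly.
  - The O7 unit can go to C8 or C6. If it takes C6, the O5 unit can only reach C8 by a Claisen–Cope relay and arrives as a 1,1-dimethylallyl group.
  - The ring B ether can close onto C2' or C4', and a meta acceptor tends to favour the crowded C2' position.
  - Tertiary allyl aryl ethers are hard to install on a chelated 5-hydroxyl and ionise at the temperature the propargyl rearrangement needs.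
- Comparison: the chosen plan is longer, but each of these positional questions is answered by connectivity (esters 3 and 7 for ring A, aldehyde 15 for ring B), not by selectivity.

**Alternative 2:** Ring B is cut at C1'–C2' and C5'–C6'. The lithium enolate of 2-acetyl-3,5,7-tris(methoxymethoxy)-6,8-bis(3-methylbut-2-enyl)-4H-chromen-4-one A4 would add to 3-(ethoxymethylidene)-6-methylhept-5-en-2-one A5 with loss of ethoxide. Aldol closure and aromatisation would give 2-[3-hydroxy-4-(3-methylbut-2-enyl)phenyl]-3,5,7-tris(methoxymethoxy)-6,8-bis(3-methylbut-2-enyl)-4H-chromen-4-one A3.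
- Merits: the 3'-oxygen and 4'-carbon pattern of ring B is fixed by acyclic precursors, and the C3 oxygen is present from the start.
- Weak points:
  - A4 is a fully built ring A/C unit, so the ring A problem is only postponed.
  - The chromone C2 is a Michael acceptor and competes with clean enolate formation.
  - The annulation has two possible pairings.
  - A3 still needs dehydrogenative closure of its prenylphenol to the chromene in the presence of two other prenyl groups, then deprotection.
  - The benzannulation has no precedent on this substrate class.
- Comparison: the route is longer and rests on an untested step. The chosen plan gets the same ring B certainty from aldehyde 15 in one step.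

**Alternative 3:** Ring A is cut into a four-carbon and a two-carbon piece. Heating 2-(3-methylbut-2-enyl)-3-(triisopropylsilyloxy)cyclobut-2-en-1-one A7 with triisopropyl(5-methylhex-4-en-1-ynyloxy)silane A8 should give 2,4-bis(3-methylbut-2-enyl)-3,5-bis(triisopropylsilyloxy)phenol A6. The sequence is electrocyclic opening, [2+2] addition, a second opening and 6π closure (Danheiser benzannulation).
- Merits: regiocontrol is by connectivity, as in the chosen plan. The conditions are neutral and there is no C- against O-closure issue, so the ring closure itself is probably more reliable. A6 also arrives with its oxygens differentiated, the free hydroxyl lying next to the open carbon. This is a real advantage over the symmetrical triol 9.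
- Weak points: A7 is a moisture-sensitive vinylogous silyl ester and A8 needs an ynolate homologation and O-silylation, so each partner costs several delicate steps. Bulky silyl ethers are poor directors for the acid-free acylation that must follow.
- Comparison: the chosen plan reaches ring A from two one-step precursors made from bulk chemicals. It needs no oxygen differentiation, because all three oxygens take the same MOM group and the two ortho oxygens are equivalent.

Key step: step 3

## Route

Remark on the chemistry: 8 and 20 are drawn as keto forms but will be largely enolised. Their single sp3 stereocentre, like that of 16, is racemic, labile and erased in the next bond-forming event. The target has no stereocentre.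

Step 1
Reactants: 1 methyl acetoacetate; 2 1-bromo-3-methylbut-2-ene (prenyl bromide)
Product: 3 methyl 7-methyl-3-oxooct-6-enoate
Conditions: NaH, THF, 0 °C; n-BuLi, 0 °C; then 2, 0 °C to rt; aq. NH4Cl
Reagents that add atoms: none
Why: γ-Alkylation of a β-keto ester dianion; the less stabilised γ-carbanion is the more nucleophilic site, so the SN2 reaction with the primary allylic bromide should occur there and not at the α-carbon.

Step 2
Reactants: 4 2-methylbut-3-en-2-ol; 5 trimethyl orthoacetate
Product: 7 methyl 5-methylhex-4-enoate, via ketene acetal 6 (not isolated)
Conditions: EtCO2H (cat.), 5 (excess, neat), 110–140 °C, MeOH distilled off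
Reagents that add atoms: none
Why: Johnson–Claisen orthoester rearrangement; acid-catalysed exchange and loss of methanol give the mixed ketene acetal, whose [3,3] shift places the new C–C bond on the vinyl terminus and leaves the trisubstituted alkene, which has no geometry to control.

Step 3
Reactants: 3 methyl 7-methyl-3-oxooct-6-enoate; 7 methyl 5-methylhex-4-enoate
Product: 9 2,4-bis(3-methylbut-2-enyl)benzene-1,3,5-triol, via dioxo ester 8 (not isolated)
Conditions: 3 (2 equiv), NaH then n-BuLi, THF, 0 °C; 7 (1 equiv), 0 °C to rt; then NaOMe (excess), MeOH, 65 °C; cold dil. HCl to pH 4, under argon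
Reagents that add atoms: none
Why: The dianion of 3 attacks the ester carbonyl of 7 through its γ-carbon (C4) in a crossed Claisen condensation, the known γ-acylation of β-keto ester dianions by esters, and the second equivalent of dianion takes up the acidic proton of dioxo ester 8 so that the acylation is not reversed. Methoxide in hot methanol then equilibrates the enolates of 8 until the C6 enolate adds to the C1 ester carbonyl, a Dieckmann condensation of the kind that converts δ-keto esters into cyclohexane-1,3-diones and 3,5-dioxo esters into phloroglucinols. The ring closes in a 6-exo-trig (enol-exo) mode, and loss of methoxide gives a cyclohexane-1,3,5-trione that tautomerises at once to the benzenetriol. No stereocentre is created in 9; the C4 centre of 8 is racemic and disappears on aromatisation. The step needs γ- over α-acylation, which the dianion secures because the α-carbon remains part of a stabilised, unreactive enolate. It also needs C- over O-acylation in the closure: O-acylation gives a 4-hydroxy-2-pyranone, but excess methoxide reopens this lactone to 8 while formation of the phloroglucinolate is irreversible, so the equilibrium should drain to 9. Because each prenyl group is already bonded to the carbon that becomes C2 or C4 of the triol, the substitution pattern follows from connectivity and not from selectivity.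

Step 4
Reactants: 9 2,4-bis(3-methylbut-2-enyl)benzene-1,3,5-triol
Product: 10 1,3,5-tris(methoxymethoxy)-2,4-bis(3-methylbut-2-enyl)benzene
Conditions: NaH, MOMCl, DMF, 0 °C to rt
Reagents that add atoms: chloromethyl methyl ether (MOMCl), COCCl
Why: Williamson-type O-alkylation; a hard chloromethyl ether with sodium phenoxides in a dipolar aprotic solvent should favour oxygen over ring carbon, and the small MOM group also reaches the hydroxyl between the two prenyl groups.

Step 5
Reactants: 11 methyl glycolate
Product: 12 methyl 2-(methoxymethoxy)acetate
Conditions: MOMCl, i-Pr2NEt, CH2Cl2, 0 °C to rt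
Reagents that add atoms: chloromethyl methyl ether (MOMCl), COCCl
Why: Standard acetal protection of a primary alcohol under amine base; the ester is untouched.

Step 6
Reactants: 12 methyl 2-(methoxymethoxy)acetate
Product: 13 N-methoxy-2-(methoxymethoxy)-N-methylacetamide
Conditions: MeNH(OMe)·HCl, i-PrMgCl, THF, −20 to 0 °C
Reagents that add atoms: N,O-dimethylhydroxylamine hydrochloride, CNOC.Cl
Why: Direct ester aminolysis by the magnesium amide of N,O-dimethylhydroxylamine (Weinreb amide formation); the unhindered methyl ester should react cleanly at low temperature.

Step 7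
Reactants: 10 1,3,5-tris(methoxymethoxy)-2,4-bis(3-methylbut-2-enyl)benzene; 13 N-methoxy-2-(methoxymethoxy)-N-methylacetamide
Product: 14 2-(methoxymethoxy)-1-[2,4,6-tris(methoxymethoxy)-3,5-bis(3-methylbut-2-enyl)phenyl]ethan-1-one
Conditions: n-BuLi, THF, 0 °C; then 13, −78 to 0 °C; aq. NH4Cl
Reagents that add atoms: none
Why: Directed ortho-metalation at the only ring C–H, which lies between two coordinating MOM ethers, followed by Weinreb ketone synthesis; the chelated tetrahedral adduct should prevent a second addition, and no acid touches the prenyl groups.

Step 8
Reactants: 15 4-bromo-2-hydroxybenzaldehyde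
Product: 17 7-bromo-2,2-dimethyl-2H-chromene, via allylic alcohol 16 (not isolated)
Conditions: Me2C=CHMgBr (2.3 equiv), THF, 0 °C; aq. NH4Cl; then p-TsOH (cat.), toluene, 60 °C
Reagents that add atoms: 2-methylprop-1-enylmagnesium bromide, CC(C)=C[Mg]Br
Why: Grignard 1,2-addition to the aldehyde after deprotonation of the phenol, then acid-promoted loss of water to a dienyl ortho-quinone methide that closes by oxa-6π electrocyclisation; the aldehyde carbon becomes C4, so the bromine is fixed at C7, and the carbinol centre of 16 is racemic and lost on dehydration.

Step 9
Reactants: 17 7-bromo-2,2-dimethyl-2H-chromene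
Product: 18 2,2-dimethyl-2H-chromene-7-carboxylic acid
Conditions: n-BuLi, THF, −78 °C; CO2; aq. HCl
Reagents that add atoms: carbon dioxide, O=C=O
Why: Bromine–lithium exchange and carboxylation of the aryllithium; the chromene has no acidic or electrophilic site that competes at −78 °C.

Step 10
Reactants: 14 2-(methoxymethoxy)-1-[2,4,6-tris(methoxymethoxy)-3,5-bis(3-methylbut-2-enyl)phenyl]ethan-1-one; 18 2,2-dimethyl-2H-chromene-7-carboxylic acid
Product: 20 1-(2,2-dimethyl-2H-chromen-7-yl)-2-(methoxymethoxy)-3-[2,4,6-tris(methoxymethoxy)-3,5-bis(3-methylbut-2-enyl)phenyl]propane-1,3-dione (racemic), via acid chloride 19 (not isolated)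
Conditions: 18, (COCl)2, DMF (cat.), CH2Cl2, rt, evaporate; 14, LiN(SiMe3)2 (2.2 equiv), THF, −78 °C; then 19, −78 to 0 °C; aq. NH4Cl
Reagents that add atoms: none
Why: Crossed Claisen-type C-aroylation of a ketone lithium enolate by an aroyl chloride, as used for flavone 1,3-diketones; 14 has a single enolisable position, the second equivalent of base deprotonates the product and shields it from further acylation, and the new sp3 centre is racemic, enolisable and becomes sp2 in step 11.

Step 11
Reactants: 20 1-(2,2-dimethyl-2H-chromen-7-yl)-2-(methoxymethoxy)-3-[2,4,6-tris(methoxymethoxy)-3,5-bis(3-methylbut-2-enyl)phenyl]propane-1,3-dione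
Product: 22 target, via flavonol MOM ether 21 (not isolated)
Conditions: HCl (3 M aq.), MeOH, 50 °C
Reagents that add atoms: none
Why: Acid-catalysed acetal exchange frees the phenols; either of the two equivalent ortho hydroxyls adds to the ring B ketone and water is lost, the cyclodehydration that ends a Baker–Venkataraman flavone synthesis. The enol MOM ether on C3, activated by the adjacent carbonyl, should cleave under the same conditions.

## Compound list

1 | methyl acetoacetate | COC(=O)CC(C)=O | starting material
2 | 1-bromo-3-methylbut-2-ene (prenyl bromide) | CC(C)=CCBr | starting material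
3 | methyl 7-methyl-3-oxooct-6-enoate | COC(=O)CC(=O)CCC=C(C)C | intermediate
4 | 2-methylbut-3-en-2-ol | C=CC(C)(C)O | starting material
5 | trimethyl orthoacetate | COC(C)(OC)OC | starting material
6 | 3-[(1-methoxyethenyl)oxy]-3-methylbut-1-ene (mixed ketene acetal) | C=C(OC)OC(C)(C)C=C | intermediate (not isolated)
7 | methyl 5-methylhex-4-enoate | COC(=O)CCC=C(C)C | intermediate
8 | methyl 9-methyl-4-(3-methylbut-2-enyl)-3,5-dioxodec-8-enoate (racemic) | COC(=O)CC(=O)C(CC=C(C)C)C(=O)CCC=C(C)C | intermediate (not isolated)
9 | 2,4-bis(3-methylbut-2-enyl)benzene-1,3,5-triol | CC(C)=CCc1c(O)cc(O)c(CC=C(C)C)c1O | intermediate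
10 | 1,3,5-tris(methoxymethoxy)-2,4-bis(3-methylbut-2-enyl)benzene | COCOc1cc(OCOC)c(CC=C(C)C)c(OCOC)c1CC=C(C)C | intermediate
11 | methyl glycolate | COC(=O)CO | starting material
12 | methyl 2-(methoxymethoxy)acetate | COCOCC(=O)OC | intermediate
13 | N-methoxy-2-(methoxymethoxy)-N-methylacetamide | COCOCC(=O)N(C)OC | intermediate
14 | 2-(methoxymethoxy)-1-[2,4,6-tris(methoxymethoxy)-3,5-bis(3-methylbut-2-enyl)phenyl]ethan-1-one | COCOCC(=O)c1c(OCOC)c(CC=C(C)C)c(OCOC)c(CC=C(C)C)c1OCOC | intermediate
15 | 4-bromo-2-hydroxybenzaldehyde | O=Cc1ccc(Br)cc1O | starting material
16 | 5-bromo-2-(1-hydroxy-3-methylbut-2-enyl)phenol (racemic) | CC(C)=CC(O)c1ccc(Br)cc1O | intermediate (not isolated)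
17 | 7-bromo-2,2-dimethyl-2H-chromene | CC1(C)C=Cc2ccc(Br)cc2O1 | intermediate
18 | 2,2-dimethyl-2H-chromene-7-carboxylic acid | CC1(C)C=Cc2ccc(C(=O)O)cc2O1 | intermediate
19 | 2,2-dimethyl-2H-chromene-7-carbonyl chloride | CC1(C)C=Cc2ccc(C(=O)Cl)cc2O1 | intermediate (not isolated)
20 | 1-(2,2-dimethyl-2H-chromen-7-yl)-2-(methoxymethoxy)-3-[2,4,6-tris(methoxymethoxy)-3,5-bis(3-methylbut-2-enyl)phenyl]propane-1,3-dione (racemic) | COCOC(C(=O)c1ccc2C=CC(C)(C)Oc2c1)C(=O)c1c(OCOC)c(CC=C(C)C)c(OCOC)c(CC=C(C)C)c1OCOC | intermediate
21 | 2-(2,2-dimethyl-2H-chromen-7-yl)-5,7-dihydroxy-3-(methoxymethoxy)-6,8-bis(3-methylbut-2-enyl)-4H-chromen-4-one | COCOc1c(-c2ccc3C=CC(C)(C)Oc3c2)oc2c(CC=C(C)C)c(O)c(CC=C(C)C)c(O)c2c1=O | intermediate (not isolated)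
22 | 2-(2,2-dimethyl-2H-chromen-7-yl)-3,5,7-trihydroxy-6,8-bis(3-methylbut-2-enyl)-4H-chromen-4-one | CC(C)=CCc1c(O)c(CC=C(C)C)c2oc(-c3ccc4c(c3)OC(C)(C)C=C4)c(O)c(=O)c2c1O | target

## Step count and risk

Total: 11 steps. Longest linear sequence: 6 steps (1, 3, 4, 7, 10, 11).

**Step 3 (key step).** Proton transfer from the enolisable ester 7 to the hindered secondary γ-carbanion may outrun acylation and return 3. In the closure, the nucleophilic carbon is only singly activated, so lactonisation through oxygen or methanolytic retro-Claisen cleavage of 8 may compete with the slow C-acylation. The fallback abandons ring construction and sets out from prenyl bromide 2. Commercial benzene-1,3,5-triol F1 is converted with NaH and MOMCl into 1,3,5-tris(methoxymethoxy)benzene F2. Lithiation with n-BuLi in THF at 0 °C and alkylation with 2 should give 1,3,5-tris(methoxymethoxy)-2-(3-methylbut-2-enyl)benzene F3. A second lithiation at one of the two equivalent remaining ring positions and alkylation with 2 comes back to the route at 10. Steps 1 to 4 are then replaced by three steps.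

**Step 11.** While the acetals are being cleaved, the freed phenols may add to the neighbouring prenyl alkenes to give chromans, or HCl and methanol may add across them. The fallback sets out from 20 and separates deprotection from ring closure. Me3SiOTf with 2,2'-bipyridyl in CH2Cl2 at 0 °C, then water, should remove all four MOM groups under nearly neutral conditions. This gives 1-(2,2-dimethyl-2H-chromen-7-yl)-2-hydroxy-3-[2,4,6-trihydroxy-3,5-bis(3-methylbut-2-enyl)phenyl]propane-1,3-dione F4. Brief warming in acetic acid with sodium acetate should cyclodehydrate it, coming back at 22.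

**Step 10.** The crowded α-alkoxy enolate may be acylated on oxygen to an enol ester, or the diketone enolate may take up a second aroyl group. The fallback sets out from 17 and 14 and forms the same C–C bond by aldol addition and oxidation. Bromine–lithium exchange on 17 and quenching with N,N-dimethylformamide gives 2,2-dimethyl-2H-chromene-7-carbaldehyde F5. The lithium enolate of 14 (LiN(i-Pr)2, THF, −78 °C) adds to it to give 3-(2,2-dimethyl-2H-chromen-7-yl)-3-hydroxy-2-(methoxymethoxy)-1-[2,4,6-tris(methoxymethoxy)-3,5-bis(3-methylbut-2-enyl)phenyl]propan-1-one F6 as a diastereomer mixture. Dess–Martin periodinane buffered with NaHCO3 oxidises it, coming back at 20.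

**Step 7.** Deprotonation may stray to the benzylic-allylic CH2 groups of the prenyl chains, each of which is also flanked by MOM ethers, so the amide would then be attacked by the wrong carbanion. The fallback sets out from 10 and fixes the metalation site with a halogen. N-Bromosuccinimide in acetonitrile at −30 °C should substitute the very electron-rich ring faster than it attacks the isolated alkenes. This gives 2-bromo-1,3,5-tris(methoxymethoxy)-4,6-bis(3-methylbut-2-enyl)benzene F7. Exchange with t-BuLi at −78 °C and addition of 13 comes back at 14.

**Step 8.** The dienyl ortho-quinone methide may oligomerise or be trapped by a second molecule of alcohol 16 before it electrocyclises. The fallback sets out from 15 and generates the same intermediate under basic conditions at low temperature. Di-tert-butyl dicarbonate converts 15 into 5-bromo-2-formylphenyl tert-butyl carbonate F8. Addition of 2-methylprop-1-enylmagnesium bromide at −78 °C gives an alkoxide that takes over the carbonate group and eliminates it on warming. The quinone methide formed this way closes to the chromene, coming back at 17.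

## Further compounds

F1 | step 3 | benzene-1,3,5-triol (phloroglucinol) | Oc1cc(O)cc(O)c1
F2 | step 3 | 1,3,5-tris(methoxymethoxy)benzene | COCOc1cc(OCOC)cc(OCOC)c1
F3 | step 3 | 1,3,5-tris(methoxymethoxy)-2-(3-methylbut-2-enyl)benzene | COCOc1cc(OCOC)c(CC=C(C)C)c(OCOC)c1
F4 | step 11 | 1-(2,2-dimethyl-2H-chromen-7-yl)-2-hydroxy-3-[2,4,6-trihydroxy-3,5-bis(3-methylbut-2-enyl)phenyl]propane-1,3-dione (racemic) | OC(C(=O)c1ccc2C=CC(C)(C)Oc2c1)C(=O)c1c(O)c(CC=C(C)C)c(O)c(CC=C(C)C)c1O
F5 | step 10 | 2,2-dimethyl-2H-chromene-7-carbaldehyde | CC1(C)C=Cc2ccc(C=O)cc2O1
F6 | step 10 | 3-(2,2-dimethyl-2H-chromen-7-yl)-3-hydroxy-2-(methoxymethoxy)-1-[2,4,6-tris(methoxymethoxy)-3,5-bis(3-methylbut-2-enyl)phenyl]propan-1-one (racemic diastereomer mixture) | COCOC(C(O)c1ccc2C=CC(C)(C)Oc2c1)C(=O)c1c(OCOC)c(CC=C(C)C)c(OCOC)c(CC=C(C)C)c1OCOC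
F7 | step 7 | 2-bromo-1,3,5-tris(methoxymethoxy)-4,6-bis(3-methylbut-2-enyl)benzene | COCOc1c(Br)c(OCOC)c(CC=C(C)C)c(OCOC)c1CC=C(C)C
F8 | step 8 | 5-bromo-2-formylphenyl tert-butyl carbonate | CC(C)(C)OC(=O)Oc1cc(Br)ccc1C=O
A1 | alternative 1 | 3-benzoate of the target | CC(C)=CCc1c(O)c(CC=C(C)C)c2oc(-c3ccc4c(c3)OC(C)(C)C=C4)c(OC(=O)c3ccccc3)c(=O)c2c1O
A2 | alternative 1 | 5,7-bis(2-methylbut-3-en-2-yloxy)-2-[3-(2-methylbut-3-yn-2-yloxy)phenyl]-4-oxo-4H-chromen-3-yl benzoate | C=CC(C)(C)Oc1cc(OC(C)(C)C=C)c2c(c1)oc(-c1cccc(OC(C)(C)C#C)c1)c(OC(=O)c1ccccc1)c2=O
A3 | alternative 2 | 2-[3-hydroxy-4-(3-methylbut-2-enyl)phenyl]-3,5,7-tris(methoxymethoxy)-6,8-bis(3-methylbut-2-enyl)-4H-chromen-4-one | CC(C)=CCc1ccc(-c2oc3c(CC=C(C)C)c(OCOC)c(CC=C(C)C)c(OCOC)c3c(=O)c2OCOC)cc1O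
A4 | alternative 2 | 2-acetyl-3,5,7-tris(methoxymethoxy)-6,8-bis(3-methylbut-2-enyl)-4H-chromen-4-one | CC(=O)c1oc2c(CC=C(C)C)c(OCOC)c(CC=C(C)C)c(OCOC)c2c(=O)c1OCOC
A5 | alternative 2 | 3-(ethoxymethylidene)-6-methylhept-5-en-2-one | CCOC=C(CC=C(C)C)C(C)=O
A6 | alternative 3 | 2,4-bis(3-methylbut-2-enyl)-3,5-bis(triisopropylsilyloxy)phenol | CC(C)=CCc1c(O)cc(O[Si](C(C)C)(C(C)C)C(C)C)c(CC=C(C)C)c1O[Si](C(C)C)(C(C)C)C(C)C
A7 | alternative 3 | 2-(3-methylbut-2-enyl)-3-(triisopropylsilyloxy)cyclobut-2-en-1-one | CC(C)=CCC1=C(O[Si](C(C)C)(C(C)C)C(C)C)CC1=O
A8 | alternative 3 | triisopropyl(5-methylhex-4-en-1-ynyloxy)silane | CC(C)=CCC#CO[Si](C(C)C)(C(C)C)C(C)C
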